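(Readings and results are simulated from invented constants; noise was put on by code.)

The grey flask gains 0.0433 min⁻¹ of its charge per minute up to 3.00 min, far faster than the 0.00400 min⁻¹ between 5.00 min and 10.0 min, and I must decide what that flat stretch means.

| flask | starting material | second substrate | free enzyme | temperature | remark | time |
|---|---|---|---|---|---|---|
| grey | 10 mM | 10 mM | 6.9 µM | 37 °C | the very flask that is asked about, followed so far |  |
| violet | 10 mM | 10 mM | 6.9 µM | 43 °C | run made earlier |  |
| flask | 10 mM | 10.0 mM | 6.9 µM | 37 °C |  | 20 min |

| run | time / min | target / % |
|---|---|---|
| grey | 1.50 | 6 |
| grey | 3.00 | 13 |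
| grey | 5.00 | 12 |
| grey | 6.00 | 12 |
| grey | 8.00 | 14 |
| grey | 10.0 | 14 |
| grey | 12.0 | 24 |
| violet | 1.50 | 4 |
| violet | 3.00 | 13 |
| violet | 5.00 | 13 |
| violet | 6.00 | 17 |
| violet | 8.00 | 19 |
| violet | 10.0 | 17 |
| violet | 12.0 | 15 |

(scatter of a reading: 2 percentage points)

- epsilon: at 20 min add free enzyme, 100% of the amount charged, then wait 6.0 min
- theta: change nothing and wait 6.0 min more
- alpha: at 20 min take out 90% of the target then present, then wait 6.0 min

- removed target is counted in
- the earlier runs were read with a standard deviation of 2 percentage points
- steps thought possible: complex A -> free enzyme + target; complex B -> free enzyme + second product; second substrate + free enzyme <-> complex B; target -> over-reaction product; free enzyme -> unfolded enzyme; starting material + free enzyme <-> complex A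
- additions bring no volume worth counting

- target, in percent of the starting material first charged, at 20 min
- what to do for the largest gain in target; "none" if nothing gains more than 2 percentage points (epsilon / theta / alpha / none)
- target present, with what was taken out counted in, in percent of the starting material first charged, after epsilon
- target present, with what was taken out counted in, in percent of the starting material first charged, after theta

The bench rule, target grows with time, would give 86.6% at 20 min, but the grey readings from 5.00 min on average 15.2%, high reading included. I read this level as a balance: target enters at the early rate and leaves by over-reaction, so one target molecule stays on average the level divided by the entry rate, 3.51 min. The rule therefore stops near that stay, and 20 min is 5.70 stays. The violet readings sag from 19% to 15%, a hint within the scatter, and dead enzyme remains possible, though removed target is counted in and so costs little to take out.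

Now I follow molecules. A target molecule left in the flask survives 6.0 min with chance 0.181. The readings do not tell how far making has fallen by 20 min, so I assume, as a guess, that making follows the starting material and that this drains at the early rate, which puts making at 42.0% of the rate of loss at 20 min. I commit to about 15.2% at 20 min, then 7.98% after theta and 13.2% after epsilon, while alpha shields target and stands 11 percentage points above theta, at 19.2%, so alpha is my choice.

The forecast gives 16%, 27% after epsilon, 16% after theta and epsilon as best, on the ground “Fresh enzyme should restart production”.

The simulation gives 18.3%, 16.7% after epsilon, 13.1% after theta, and alpha as best, with a gain of 5.7 points.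

    complex A → free enzyme + target (k = 3.30 s⁻¹, Ea = 74.0 kJ mol⁻¹)
    complex B → free enzyme + second product (k = 6.80 s⁻¹, Ea = 65.0 kJ mol⁻¹)
    second substrate + free enzyme ⇌ complex B (K = 280 M⁻¹, k = 66000 M⁻¹ s⁻¹, Ea = 30.0 kJ mol⁻¹, ΔH = 4.00 kJ mol⁻¹)
    target → over-reaction product (k = 0.00300 s⁻¹, Ea = 87.0 kJ mol⁻¹)
    free enzyme → unfolded enzyme (k = 8.20 × 10⁻⁵ s⁻¹, Ea = 193 kJ mol⁻¹)
    starting material + free enzyme ⇌ complex A (K = 94.0 M⁻¹, k = 14000 M⁻¹ s⁻¹, Ea = 20.0 kJ mol⁻¹, ΔH = −19.0 kJ mol⁻¹)
    (constants at 37 °C)

At 20 min the flask is not at rest: 26% of the starting material stands unbound beside 18.3% target and 55.3% over-reaction product, and target is made at 76.4% of the rate at which it is used up, more than the 42.0% I guessed, so making does not follow the starting material as I assumed. Alpha stands 11 points above theta, against my 11 points. Ten times the time is 57.0 of my stays, and at 200 min the flask holds 0% target and >99.9% over-reaction product.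

For the neighbour charged with 40 mM of starting material, the same stay and the same percentage entry rate give 15.2% target. The simulation gives 11.8% at 20 min in that neighbour, with 58.5% of its starting material left.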